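## The problem

Compound 19 is a furofuran: ring A (C1, C2, O3, C4, C5) and ring B (C1, C5, C6, O7, C8) are two tetrahydrofurans that share the C1–C5 bond and can only be cis-fused. It has four contiguous stereocentres, the fully substituted acetoxy-bearing bridgehead C1, the bridgehead C5, and the benzylic carbons C2 (guaiacyl) and C6 (veratryl), each with its aryl group on the convex face. Because the two arenes differ, the halves cannot come from a dimerisation and each arene has to arrive with its own fragment. C6 is the one centre that a catalyst can set in a simple monocyclic precursor; inside a ring B precursor it can then steer bond formation at C5 and C1 to the opposite face, whereas C2 lies out of its reach and is better left to thermodynamic control at a stage where it can epimerise. Both benzylic C–O bonds (C2–O3 and C6–O7) sit next to electron-rich arenes and ionise under protic or Lewis acid, and the free phenol para to C2 can expel O3 as a quinone methide. The tertiary acetate would not survive hydride reagents, so it has to go on last, onto a hindered alcohol. The enabling feature is that C2, C1, C5 and C4 of ring A, taken without O3, are the four carbons of a cyclobutanone with C4 as the carbonyl carbon and oxygen on C1. Such a ring is the [2+2] adduct of an arylketene (C2, C4) with the C1=C5 silyl enol ether of a ring B ketone, and its strain invites the later insertion of O3 beside the benzylic C2.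

## Retrosynthesis

**19 back to 17 and 16.** The acetyl C–O bond at C1 is cut first, because the tertiary acetate is the group least compatible with the reductions that ring A needs. Diol 17 is acetylated on both hydroxyls to 18 and the aryl acetate alone is removed again. This avoids any need to tell a phenol from a tertiary alcohol in the acylation itself. 17 comes from the bis-silyl ether 16 by cleaving both Si–O bonds at once. The forward steps must acylate a hindered bridgehead alcohol and then discriminate an aryl ester from a tertiary alkyl ester.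

**16 back to 14.** The C4 methylene is traced to a lactone carbonyl, reached through lactol 15. This adds no skeletal complexity and puts the carbonyl at C4, exactly where an oxygen-insertion retron needs it. The forward reduction must take C4 from ester to ether level without ionising the two benzylic ethers.

**14 back to 13.** The C2–O3 bond is cut as a Baeyer–Villiger retron, which turns the ring A lactone into cyclobutanone 13. Cutting C4–O3 instead would lead to a hydroxy acid with C2 already oxygenated, which is no simpler. Removing O3 leaves a carbocycle that one cycloaddition can make. The forward reaction must migrate C2, not C5, and keep the C2 configuration.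

**13 back to 6 and 11.** The C1–C2 and C4–C5 bonds are cut together, giving arylketene 11 and silyl enol ether 6. The other pairing of cyclobutane bonds (C1–C5 and C2–C4) would need an aryl-substituted enol and a ring-forming acylation, and would not use C6 for control. The chosen cut gives two fragments of similar size, each carrying one arene, and leaves the C1 oxygen in place as the enol ether oxygen. The forward reaction needs head-to-tail regiochemistry, approach anti to the veratryl group on C6, and the C2 aryl group exo, if necessary after epimerisation of 12.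

**6 back to 4, 3, 1 and 2.** The O–Si bond of 6 leads to ketone 4, which must enolise towards C5 and not towards C8. In 4 the O7–C8 bond and the C1 carbonyl are traced to the terminal alkyne of homopropargylic alcohol 3. This is the carbene O–H insertion logic of a diazoketone, but without the diazo compound and the protecting-group steps it would need. Cutting C5–C6 of 3 gives aldehyde 1 and allenylboronate 2, and a catalytic asymmetric propargylation sets C6, the only stereocentre taken from a catalyst.

**11 back to 10, 9 and 7.** The ketene is made in the flask from acid chloride 10. This comes from acid 9, which is homovanillic acid 7 with its phenol masked as a silyl ether that tolerates acid chloride formation and amine base.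

## Roads not taken

Alternative 1: a base-triggered domino between cis-aryl glycidol A1 and arylidene malonate A2. The glycidol alkoxide adds to A2 (C2–O3), the malonate anion opens the epoxide at C5 with inversion (C1–C5, ring A), and the freed C6 alkoxide lactonises onto the cis ester (O7–C8, ring B) to give A3.
- Merits: three bonds and both rings form in one operation from two fragments of equal weight. In bonds per step this is better than the chosen plan.
- Weak points: C1 ends up carrying a carboxyl carbon, not oxygen. Reaching the acetate needs a decarboxylative oxygenation at a quaternary bridgehead next to a lactone, and the C8 lactone still has to be reduced.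
- Further weak points: C2 is set in a reversible oxa-Michael step with no strong bias, and A1 needs an asymmetric epoxidation of a Z-cinnamyl alcohol, the least selective substrate class for that reaction.
- Comparison: the chosen plan forms fewer bonds in its key step, but has the C1 oxygen in place from the start and ends with functional-group changes only.

Alternative 2: acid-promoted opening of epoxy tert-butyl ester A4. The ester carbonyl oxygen attacks benzylic C2 with inversion and isobutene is lost, giving hydroxy lactone A5 with the epoxide oxygen left on C1.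
- Merits: C1 and C2 come from a reagent-controlled epoxidation of a trisubstituted allylic alcohol, and the C1 oxygen is installed with them. This control of absolute configuration is more secure than the substrate-controlled facial selectivity the chosen plan relies on.
- Weak points: the electron-rich benzylic C2 gives the opening carbocation character, so inversion may leak. A5 holds only ring A and two of the four stereocentres.
- Further weak points: ring B still needs the C5–C6 bond, for example by a lactone enolate aldol with 1, plus the C6–O7 closure and the lactone reduction. C5 and C6 would be set with weaker control and at greater length.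
- Comparison: the chosen plan sets against the better absolute control a single step that makes two C–C bonds and three stereocentres.

Alternative 3: spiro benzylidene acetal lactone A6 is converted into its silyl ketene acetal and the acetal is ionised with a silyl triflate. C5 attacks the tethered C6 oxocarbenium ion, closing ring B and releasing the C1 oxygen to give A7.
- Merits: A7 is the desilylated counterpart of lactone 14, reached with no question of Baeyer–Villiger regiochemistry and with C2–O3 already in place. In that respect it is the safer road.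
- Weak points: A6 presupposes a ring A lactone with C1 and C2 already set, such as A5, so the sequence before the key step is longer.
- Further weak points: the closure is a 5-endo attack on the oxocarbenium ion; C6 is fixed in that step with no controlling element beyond product stability; and the Lewis acid meets two ionisable benzylic positions.
- Comparison: the chosen plan sets C6 first, by an established catalytic reaction, and lets it control C5 and C1.

Key step: step 6

Remark on the chemistry: compounds 14–19 and the bicyclic F and A compounds are named with the atom numbering of the target. The (S)-phosphoric acid in step 1 is assumed to deliver the allenyl group to the Si face of 1; if the sense is the opposite, its antipode is used.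

## Route

Step 1
Reactants: 1 3,4-dimethoxybenzaldehyde; 2 allenylboronic acid pinacol ester
Product: 3 (S)-1-(3,4-dimethoxyphenyl)but-3-yn-1-ol
Conditions: (S)-TRIP [(S)-3,3'-bis(2,4,6-triisopropylphenyl)-1,1'-binaphthyl-2,2'-diyl hydrogen phosphate, 5 mol%], 4 Å MS, toluene, −20 °C; aq. NaHCO3
Reagents that add atoms: none
Why: Chiral phosphoric acid-catalysed propargylation of an aldehyde: the acid activates the boronate and the allenyl group is transferred through a closed six-membered SE2' transition state, so only the homopropargylic alcohol should form. The (S)-acid is expected to direct attack to the Si face of 1, which sets C6 as (S).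

Step 2
Reactants: 3 (S)-1-(3,4-dimethoxyphenyl)but-3-yn-1-ol
Product: 4 (S)-5-(3,4-dimethoxyphenyl)dihydrofuran-3(2H)-one
Conditions: Ph3PAuNTf2 (5 mol%), 8-methylquinoline N-oxide (1.5 equiv), ClCH2CH2Cl, rt, no added acid
Reagents that add atoms: 8-methylquinoline N-oxide, Cc1cccc2ccc[n+]([O-])c12
Why: Gold-catalysed alkyne oxidation, a known route from homopropargylic alcohols to dihydrofuran-3(2H)-ones: the N-oxide adds to the alkyne activated by monovalent gold at its internal carbon, N–O cleavage leaves an α-oxo gold carbene at the terminal carbon, and the hydroxyl group inserts into it (O7–C8). No bond to C6 is touched and no Brønsted acid is present, so the benzylic stereocentre should be kept.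

Step 3
Reactants: 4 (S)-5-(3,4-dimethoxyphenyl)dihydrofuran-3(2H)-one
Product: 6 (S)-2-(3,4-dimethoxyphenyl)-4-(triethylsilyloxy)-2,5-dihydrofuran, via lithium enolate 5 (not isolated)
Conditions: LiN(i-Pr)2 (1.1 equiv), THF, −78 °C; Et3SiCl (1.3 equiv), −78 → 0 °C; chromatography on Et3N-deactivated silica
Reagents that add atoms: chlorotriethylsilane, CC[Si](Cl)(CC)CC
Why: Kinetic enolisation and O-silylation: lithium amides deprotonate 3-oxotetrahydrofurans at the α-carbon remote from the ring oxygen (here C5), because the oxygen lone pairs disfavour a carbanion at C8, and the silyl chloride traps that regioisomer at low temperature. The C6–O7 bond lies close to the enolate plane, so β-elimination should be slow at −78 °C.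

Step 4
Reactants: 7 homovanillic acid
Product: 9 [4-(tert-butyldimethylsilyloxy)-3-methoxyphenyl]acetic acid, via bis-silylated acid 8 (not isolated)
Conditions: t-BuMe2SiCl (2.5 equiv), imidazole (5 equiv), DMF, rt; then AcOH/THF/H2O, rt
Reagents that add atoms: tert-butyldimethylsilyl chloride, CC(C)(C)[Si](C)(C)Cl
Why: Silylation of phenol and carboxylic acid followed by selective hydrolysis of the silyl ester; the aryl silyl ether is stable to aqueous acetic acid, the silyl ester is not.

Step 5
Reactants: 9 [4-(tert-butyldimethylsilyloxy)-3-methoxyphenyl]acetic acid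
Product: 10 [4-(tert-butyldimethylsilyloxy)-3-methoxyphenyl]acetyl chloride
Conditions: (COCl)2 (1.5 equiv), DMF (cat.), CH2Cl2, 0 °C → rt; evaporate, use crude
Reagents that add atoms: oxalyl chloride, O=C(Cl)C(=O)Cl
Why: Acid chloride formation through the Vilsmeier-type chloroiminium ion under mild conditions, which an aryl silyl ether tolerates.

Step 6
Reactants: 6 (S)-2-(3,4-dimethoxyphenyl)-4-(triethylsilyloxy)-2,5-dihydrofuran; 10 [4-(tert-butyldimethylsilyloxy)-3-methoxyphenyl]acetyl chloride
Product: 13 (1S,4S,5R,7R)-7-[4-(tert-butyldimethylsilyloxy)-3-methoxyphenyl]-4-(3,4-dimethoxyphenyl)-1-(triethylsilyloxy)-3-oxabicyclo[3.2.0]heptan-6-one (7-aryl exo), via arylketene 11 (not isolated), via C2-endo cyclobutanone 12 (not isolated)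
Conditions: 6 (1 equiv), Et3N (5 equiv), toluene, 80 °C; 10 (3 equiv) in toluene added over 8 h; then 80 °C until the C2 epimers are equilibrated
Reagents that add atoms: none
Why: Et3N dehydrochlorinates 10 to arylketene 11, kept dilute by slow addition so that capture by 6 can compete with dimerisation. The electrophilic central ketene carbon (future C4) bonds to the nucleophilic enol carbon C5 while the ketene CH(aryl) carbon bonds to the oxygen-bearing C1, in an asynchronous concerted [π2s + π2a] cycloaddition; this is the known thermal ketene–silyl enol ether [2+2] route to 3-silyloxycyclobutanones. The cyclobutanone ring (C2, C1, C5, C4) closes in this one cycloaddition, and suprafacial addition to the enol ether fixes the cis fusion to ring B. The head-to-tail regiochemistry follows from the polarity of the enol ether. C5 and C1 are set by the C6 stereocentre, because the ketene should approach the dihydrofuran face anti to the veratryl group on the neighbouring carbon. The orthogonal approach of the ketene is expected to place the aryl group endo at first (12). The C2–H is benzylic and α to the ketone, so Et3N at 80 °C should epimerise it to the less crowded exo isomer 13, with the aryl group cis to the silyloxy group and turned away from ring B.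

Step 7
Reactants: 13 (1S,4S,5R,7R)-7-[4-(tert-butyldimethylsilyloxy)-3-methoxyphenyl]-4-(3,4-dimethoxyphenyl)-1-(triethylsilyloxy)-3-oxabicyclo[3.2.0]heptan-6-one
Product: 14 (1S,2R,5R,6S)-2-[4-(tert-butyldimethylsilyloxy)-3-methoxyphenyl]-6-(3,4-dimethoxyphenyl)-1-(triethylsilyloxy)-3,7-dioxabicyclo[3.3.0]octan-4-one
Conditions: m-CPBA (1.5 equiv), NaHCO3, CH2Cl2, 0 °C → rt
Reagents that add atoms: m-chloroperoxybenzoic acid, OOC(=O)c1cccc(Cl)c1
Why: Baeyer–Villiger oxidation of a strained cyclobutanone: in the Criegee adduct the benzylic C2, which carries the electron-rich arene, should migrate in preference to C5, which is flanked by two C–O bonds. Migration proceeds with retention, so the C2–O3 bond forms with the C2 configuration intact.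

Step 8
Reactants: 14 (1S,2R,5R,6S)-2-[4-(tert-butyldimethylsilyloxy)-3-methoxyphenyl]-6-(3,4-dimethoxyphenyl)-1-(triethylsilyloxy)-3,7-dioxabicyclo[3.3.0]octan-4-one
Product: 15 (1S,2R,5R,6S)-2-[4-(tert-butyldimethylsilyloxy)-3-methoxyphenyl]-6-(3,4-dimethoxyphenyl)-1-(triethylsilyloxy)-3,7-dioxabicyclo[3.3.0]octan-4-ol (lactol, both C4 epimers)
Conditions: i-Bu2AlH (1.2 equiv), CH2Cl2, −78 °C; aq. KNaC4H4O6 (potassium sodium tartrate)
Reagents that add atoms: none
Why: Partial reduction of a γ-lactone to the lactol; the tetrahedral aluminium alkoxide is stable at −78 °C and both silyl ethers are inert to the hydride.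

Step 9
Reactants: 15 (1S,2R,5R,6S)-2-[4-(tert-butyldimethylsilyloxy)-3-methoxyphenyl]-6-(3,4-dimethoxyphenyl)-1-(triethylsilyloxy)-3,7-dioxabicyclo[3.3.0]octan-4-ol
Product: 16 (1S,2R,5R,6S)-2-[4-(tert-butyldimethylsilyloxy)-3-methoxyphenyl]-6-(3,4-dimethoxyphenyl)-1-(triethylsilyloxy)-3,7-dioxabicyclo[3.3.0]octane
Conditions: Et3SiH (3 equiv), BF3·OEt2 (1.5 equiv), CH2Cl2, −78 → −40 °C; cold aq. NaHCO3
Reagents that add atoms: none
Why: Ionic hydrogenation of a lactol: BF3·OEt2 ionises the C4–OH bond to the ring A oxocarbenium ion and Et3SiH reduces it to CH2, so no new stereocentre arises. At −78 °C the lactol should ionise far faster than either benzylic ether.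

Step 10
Reactants: 16 (1S,2R,5R,6S)-2-[4-(tert-butyldimethylsilyloxy)-3-methoxyphenyl]-6-(3,4-dimethoxyphenyl)-1-(triethylsilyloxy)-3,7-dioxabicyclo[3.3.0]octane
Product: 17 (1S,2R,5R,6S)-6-(3,4-dimethoxyphenyl)-2-(4-hydroxy-3-methoxyphenyl)-3,7-dioxabicyclo[3.3.0]octan-1-ol
Conditions: Bu4NF (3 equiv), AcOH (3 equiv), THF, 0 °C → rt
Reagents that add atoms: none
Why: Fluoride cleaves both Si–O bonds, the aryl silyl ether quickly and the tertiary triethylsilyl ether more slowly. The acetic acid buffer keeps phenoxide and alkoxide from accumulating, which guards against quinone methide formation at C2.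

Step 11
Reactants: 17 (1S,2R,5R,6S)-6-(3,4-dimethoxyphenyl)-2-(4-hydroxy-3-methoxyphenyl)-3,7-dioxabicyclo[3.3.0]octan-1-ol
Product: 19 (1S,2R,5R,6S)-6-(3,4-dimethoxyphenyl)-2-(4-hydroxy-3-methoxyphenyl)-3,7-dioxabicyclo[3.3.0]octan-1-yl acetate (target), via diacetate 18 (not isolated)
Conditions: Ac2O (6 equiv), Et3N (8 equiv), DMAP (1 equiv), THF, 40 °C; then pyrrolidine (10 equiv), 0 °C → rt
Reagents that add atoms: acetic anhydride, CC(=O)OC(C)=O
Why: DMAP-catalysed acylation (Steglich conditions) acetylates the phenol at once and the hindered tertiary C1 hydroxyl more slowly. Pyrrolidine then aminolyses only the aryl acetate, since phenoxide is a far better leaving group and a tertiary alkyl acetate is inert to amines at room temperature.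

## Compound list

1 | 3,4-dimethoxybenzaldehyde | COc1ccc(C=O)cc1OC | starting material
2 | allenylboronic acid pinacol ester [4,4,5,5-tetramethyl-2-(propa-1,2-dien-1-yl)-1,3,2-dioxaborolane] | C=C=CB1OC(C)(C)C(C)(C)O1 | starting material
3 | (S)-1-(3,4-dimethoxyphenyl)but-3-yn-1-ol | C#CC[C@H](O)c1ccc(OC)c(OC)c1 | intermediate
4 | (S)-5-(3,4-dimethoxyphenyl)dihydrofuran-3(2H)-one | O=C1C[C@@H](c2ccc(OC)c(OC)c2)OC1 | intermediate
5 | lithium (S)-5-(3,4-dimethoxyphenyl)-2,5-dihydrofuran-3-olate (not isolated) | [Li+].[O-]C1=C[C@@H](c2ccc(OC)c(OC)c2)OC1 | intermediate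
6 | (S)-2-(3,4-dimethoxyphenyl)-4-(triethylsilyloxy)-2,5-dihydrofuran | CC[Si](CC)(CC)OC1=C[C@@H](c2ccc(OC)c(OC)c2)OC1 | intermediate
7 | homovanillic acid [(4-hydroxy-3-methoxyphenyl)acetic acid] | COc1cc(CC(=O)O)ccc1O | starting material
8 | tert-butyldimethylsilyl [4-(tert-butyldimethylsilyloxy)-3-methoxyphenyl]acetate (not isolated) | COc1cc(CC(=O)O[Si](C)(C)C(C)(C)C)ccc1O[Si](C)(C)C(C)(C)C | intermediate
9 | [4-(tert-butyldimethylsilyloxy)-3-methoxyphenyl]acetic acid | COc1cc(CC(=O)O)ccc1O[Si](C)(C)C(C)(C)C | intermediate
10 | [4-(tert-butyldimethylsilyloxy)-3-methoxyphenyl]acetyl chloride | COc1cc(CC(Cl)=O)ccc1O[Si](C)(C)C(C)(C)C | intermediate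
11 | [4-(tert-butyldimethylsilyloxy)-3-methoxyphenyl]ketene (not isolated) | COc1cc(C=C=O)ccc1O[Si](C)(C)C(C)(C)C | intermediate
12 | (1S,4S,5R,7S)-7-[4-(tert-butyldimethylsilyloxy)-3-methoxyphenyl]-4-(3,4-dimethoxyphenyl)-1-(triethylsilyloxy)-3-oxabicyclo[3.2.0]heptan-6-one, 7-aryl endo (not isolated) | COc1cc([C@@H]2C(=O)[C@@H]3[C@@H](c4ccc(OC)c(OC)c4)OC[C@]23O[Si](CC)(CC)CC)ccc1O[Si](C)(C)C(C)(C)C | intermediate
13 | (1S,4S,5R,7R)-7-[4-(tert-butyldimethylsilyloxy)-3-methoxyphenyl]-4-(3,4-dimethoxyphenyl)-1-(triethylsilyloxy)-3-oxabicyclo[3.2.0]heptan-6-one, cis-fused, 7-aryl exo (cis to the silyloxy group), 4-aryl trans to the cyclobutanone | COc1cc([C@H]2C(=O)[C@@H]3[C@@H](c4ccc(OC)c(OC)c4)OC[C@]23O[Si](CC)(CC)CC)ccc1O[Si](C)(C)C(C)(C)C | intermediate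
14 | (1S,2R,5R,6S)-2-[4-(tert-butyldimethylsilyloxy)-3-methoxyphenyl]-6-(3,4-dimethoxyphenyl)-1-(triethylsilyloxy)-3,7-dioxabicyclo[3.3.0]octan-4-one | COc1cc([C@H]2OC(=O)[C@@H]3[C@@H](c4ccc(OC)c(OC)c4)OC[C@]23O[Si](CC)(CC)CC)ccc1O[Si](C)(C)C(C)(C)C | intermediate
15 | (1S,2R,5R,6S)-2-[4-(tert-butyldimethylsilyloxy)-3-methoxyphenyl]-6-(3,4-dimethoxyphenyl)-1-(triethylsilyloxy)-3,7-dioxabicyclo[3.3.0]octan-4-ol, both C4 epimers | COc1cc([C@H]2OC(O)[C@@H]3[C@@H](c4ccc(OC)c(OC)c4)OC[C@]23O[Si](CC)(CC)CC)ccc1O[Si](C)(C)C(C)(C)C | intermediate
16 | (1S,2R,5R,6S)-2-[4-(tert-butyldimethylsilyloxy)-3-methoxyphenyl]-6-(3,4-dimethoxyphenyl)-1-(triethylsilyloxy)-3,7-dioxabicyclo[3.3.0]octane | COc1cc([C@H]2OC[C@@H]3[C@@H](c4ccc(OC)c(OC)c4)OC[C@]23O[Si](CC)(CC)CC)ccc1O[Si](C)(C)C(C)(C)C | intermediate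
17 | (1S,2R,5R,6S)-6-(3,4-dimethoxyphenyl)-2-(4-hydroxy-3-methoxyphenyl)-3,7-dioxabicyclo[3.3.0]octan-1-ol | COc1cc([C@H]2OC[C@@H]3[C@@H](c4ccc(OC)c(OC)c4)OC[C@]23O)ccc1O | intermediate
18 | (1S,2R,5R,6S)-2-(4-acetoxy-3-methoxyphenyl)-6-(3,4-dimethoxyphenyl)-3,7-dioxabicyclo[3.3.0]octan-1-yl acetate (not isolated) | COc1cc([C@H]2OC[C@@H]3[C@@H](c4ccc(OC)c(OC)c4)OC[C@]23OC(C)=O)ccc1OC(C)=O | intermediate
19 | (1S,2R,5R,6S)-6-(3,4-dimethoxyphenyl)-2-(4-hydroxy-3-methoxyphenyl)-3,7-dioxabicyclo[3.3.0]octan-1-yl acetate, both aryl groups exo | COc1cc([C@H]2OC[C@@H]3[C@@H](c4ccc(OC)c(OC)c4)OC[C@]23OC(C)=O)ccc1O | target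

## Step count

Total: 11 steps. Longest linear sequence: 9 steps (steps 1, 2, 3, 6, 7, 8, 9, 10, 11, from 1 to 19). The ketene branch (steps 4 and 5) joins at step 6.

## Least certain steps

**Step 6 (key step).** The amine that generates the ketene also catalyses its dimerisation, so the ketene may be consumed before it meets the trisubstituted enol ether. The ammonium chloride formed may also strip the silyl group from 6 or open the 3-silyloxycyclobutanone to a 1,3-diketone. Prolonged heating with base for the C2 equilibration could cause β-elimination. The fallback generates the ketene without base by a Wolff rearrangement. It sets out from 6 and returns at 13. The partner is made from commercial vanillic acid F1. Silylation as in step 4 gives tert-butyldimethylsilyl 4-(tert-butyldimethylsilyloxy)-3-methoxybenzoate F2 and, after hydrolysis of the silyl ester, 4-(tert-butyldimethylsilyloxy)-3-methoxybenzoic acid F3. Oxalyl chloride then gives 4-(tert-butyldimethylsilyloxy)-3-methoxybenzoyl chloride F4, and CH2N2/Et3N converts it into 2-diazo-1-[4-(tert-butyldimethylsilyloxy)-3-methoxyphenyl]ethan-1-one F5. Irradiation of F5 at 365 nm in toluene with 6 present, then warming, should release ketene 11 slowly and free of amine and chloride. The cycloadducts 12 and 13 are then equilibrated with a catalytic amount of Et3N to 13.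

**Step 2.** Without acid the quinoline released may bind the gold centre and stall turnover. If acid has to be added, the electron-rich benzylic carbinol may ionise, with racemisation or elimination. Over-oxidation of the carbene by a second N-oxide is also possible. The fallback avoids carbene chemistry altogether, sets out from 3 and returns at 4. Cycloisomerisation of 3 through a tungsten vinylidene (W(CO)6, Et3N, THF, hν) gives (S)-2-(3,4-dimethoxyphenyl)-2,3-dihydrofuran F6. Hydroboration–oxidation of F6 (BH3·THF, then NaOH/H2O2) places oxygen on the β-carbon of the enol ether and gives (5S)-5-(3,4-dimethoxyphenyl)tetrahydrofuran-3-ol F7 as a mixture at the carbinol carbon. Dess–Martin oxidation of F7 gives 4.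

**Step 7.** Migration of C5 in competition with C2 would give the regioisomeric lactone, and the peracid could attack the electron-rich arenes. The fallback replaces the peracid by light, sets out from 13 and returns at 16, so that steps 7 and 8 are bypassed. Irradiation of 13 in methanol (Pyrex filter) should cleave the C2–C4 bond on the benzylic side and close the acyl oxygen onto C2 with retention. The resulting oxacarbene inserts into the O–H bond of methanol to give the C4 methyl acetal F8. Et3SiH/BF3·OEt2 at −78 °C then reduces F8 to 16.

**Step 9.** The Lewis acid may ionise the C2–O3 or C6–O7 bond, leading to epimerisation at a benzylic centre or reductive ring opening, or may cleave the triethylsilyl ether. The fallback avoids any cation at C4, sets out from 14 and returns at 16. LiAlH4 in THF at 0 °C reduces the lactone to the ring-opened C2,C4-diol F9. MsCl/Et3N at 0 °C sulfonylates the primary hydroxyl of F9 to the primary methanesulfonate F10, which is not isolated. The benzylic C2 hydroxyl of F10 then displaces the sulfonate in a 5-exo-tet closure that leaves the C2 configuration untouched and gives 16.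

## Further compounds

F1 | step 6 | vanillic acid (4-hydroxy-3-methoxybenzoic acid, commercial) | COc1cc(C(=O)O)ccc1O
F2 | step 6 | tert-butyldimethylsilyl 4-(tert-butyldimethylsilyloxy)-3-methoxybenzoate | COc1cc(C(=O)O[Si](C)(C)C(C)(C)C)ccc1O[Si](C)(C)C(C)(C)C
F3 | step 6 | 4-(tert-butyldimethylsilyloxy)-3-methoxybenzoic acid | COc1cc(C(=O)O)ccc1O[Si](C)(C)C(C)(C)C
F4 | step 6 | 4-(tert-butyldimethylsilyloxy)-3-methoxybenzoyl chloride | COc1cc(C(Cl)=O)ccc1O[Si](C)(C)C(C)(C)C
F5 | step 6 | 2-diazo-1-[4-(tert-butyldimethylsilyloxy)-3-methoxyphenyl]ethan-1-one | COc1cc(C(=O)C=[N+]=[N-])ccc1O[Si](C)(C)C(C)(C)C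
F6 | step 2 | (S)-2-(3,4-dimethoxyphenyl)-2,3-dihydrofuran | C1=CC[C@@H](c2ccc(OC)c(OC)c2)O1
F7 | step 2 | (5S)-5-(3,4-dimethoxyphenyl)tetrahydrofuran-3-ol, both C3 epimers | OC1C[C@@H](c2ccc(OC)c(OC)c2)OC1
F8 | step 7 | (1S,2R,5R,6S)-2-[4-(tert-butyldimethylsilyloxy)-3-methoxyphenyl]-6-(3,4-dimethoxyphenyl)-4-methoxy-1-(triethylsilyloxy)-3,7-dioxabicyclo[3.3.0]octane, both C4 epimers | COc1cc([C@H]2OC(OC)[C@@H]3[C@@H](c4ccc(OC)c(OC)c4)OC[C@]23O[Si](CC)(CC)CC)ccc1O[Si](C)(C)C(C)(C)C
F9 | step 9 | ring-opened diol: ring B tetrahydrofuran carrying at C1 the triethylsilyloxy group and the CH(OH)aryl unit (C2) and at C5 the CH2OH group (C4) | COc1cc([C@@H](O)[C@@]2(O[Si](CC)(CC)CC)CO[C@H](c3ccc(OC)c(OC)c3)[C@H]2CO)ccc1O[Si](C)(C)C(C)(C)C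
F10 | step 9 | primary methanesulfonate of F9 | COc1cc([C@@H](O)[C@@]2(O[Si](CC)(CC)CC)CO[C@H](c3ccc(OC)c(OC)c3)[C@H]2COS(C)(=O)=O)ccc1O[Si](C)(C)C(C)(C)C
A1 | alternative 1 | [cis-3-(3,4-dimethoxyphenyl)oxiran-2-yl]methanol, enantiomer as drawn | OC[C@@H]1O[C@@H]1c1ccc(OC)c(OC)c1
A2 | alternative 1 | dimethyl 2-[(4-allyloxy-3-methoxyphenyl)methylidene]malonate | COC(=O)C(=Cc1ccc(OCC=C)c(OC)c1)C(=O)OC
A3 | alternative 1 | methyl 2-(4-allyloxy-3-methoxyphenyl)-6-(3,4-dimethoxyphenyl)-8-oxo-3,7-dioxabicyclo[3.3.0]octane-1-carboxylate | COc1cc([C@H]2OC[C@@H]3[C@@H](c4ccc(OC)c(OC)c4)OC(=O)[C@]23C(=O)OC)ccc1OCC=C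
A4 | alternative 2 | tert-butyl 2-{3-[4-(tert-butyldimethylsilyloxy)-3-methoxyphenyl]-2-(hydroxymethyl)oxiran-2-yl}acetate, enantiomer as drawn | CC(C)(C)OC(=O)C[C@@]1(CO)O[C@H]1c1ccc(O[Si](C)(C)C(C)(C)C)c(OC)c1
A5 | alternative 2 | 5-[4-(tert-butyldimethylsilyloxy)-3-methoxyphenyl]-4-hydroxy-4-(hydroxymethyl)dihydrofuran-2(3H)-one | COc1cc([C@H]2OC(=O)C[C@]2(O)CO)ccc1O[Si](C)(C)C(C)(C)C
A6 | alternative 3 | 6-[4-(tert-butyldimethylsilyloxy)-3-methoxyphenyl]-2-(3,4-dimethoxyphenyl)-1,3,7-trioxaspiro[4.4]nonan-8-one, acetal carbon unassigned | COc1cc([C@H]2OC(=O)C[C@]23COC(c4ccc(OC)c(OC)c4)O3)ccc1O[Si](C)(C)C(C)(C)C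
A7 | alternative 3 | 2-[4-(tert-butyldimethylsilyloxy)-3-methoxyphenyl]-6-(3,4-dimethoxyphenyl)-1-hydroxy-3,7-dioxabicyclo[3.3.0]octan-4-one | COc1cc([C@H]2OC(=O)[C@@H]3[C@@H](c4ccc(OC)c(OC)c4)OC[C@]23O)ccc1O[Si](C)(C)C(C)(C)C
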